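## Analysis of the target

Isosinensetin (17) is 5,7,8,3',4'-pentamethoxyflavone, C20H20O7. It is a 4H-chromen-4-one in which benzo ring A and pyranone ring C share the C4a–C8a bond, with a 3,4-dimethoxyphenyl ring B on C2. The molecule has no stereocentre and no stereogenic double bond, so every selectivity question is one of position. Ring A is oxygenated at C5, C7 and C8 and carries the ring oxygen O1 on C8a, which leaves C6 as its only CH. Three sites are sensitive:
- the pyranone, a vinylogous ester whose C2 is opened by hydroxide and amines;
- the C5 methoxyl peri to the C4 carbonyl, which Lewis acids remove first;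
- any free ring A phenol on the way, since a 5,8-dioxygenated ring is a hydroquinone that oxidises readily to a quinone.

The hard part is the 5,7,8 pattern: a late oxygenation of a 5,7-dioxygenated flavone has to tell C8 from C6, and the two patterns can exchange through ring opening and reclosure of 5-hydroxyflavones. The strategy rests on the fact that the oxygens on C5 and C8 are para to each other. Between them lie the C6–C7 edge (one hydrogen, one oxygen) on one side and the C4a–C8a edge on the other, which is at the same time a C=C bond of a 4-pyranone. These four pieces correspond one to one to the alkoxycarbene carbon, a carbonyl ligand, an alkyne and the alkenyl group of a Dötz benzannulation.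

## Retrosynthetic reasoning

**17 to 16.** The O–CH3 bonds at O7 and O8 are cut. The C5 methoxyl is not touched because it is carried from the carbene carbon, so the route never has to methylate a hydroxyl chelated to the C4 carbonyl. The forward reaction is an exhaustive O-methylation of catechol 16.

**16 to 15.** The C7–O bond is traced back to a C7–B bond. An alkyne cannot be relied on to deliver a free oxygen at C7, but a boryl group can be carried through the annulation and exchanged for hydroxyl at the same carbon. The forward reaction has to oxidise the C–B bond without oxidising the hydroquinone-type ring.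

**15 to 12 and 13, by way of 14.** Three ring A bonds are cut: C5–C6, C7–C8 and C8–C8a. C8 and its oxygen come from a carbonyl ligand of 12. Cutting here leaves rings B and C intact in 12, and the fusion atoms C4a and C8a are already the double bond of the pyranone. The position of O1 and the ring fusion are therefore fixed before ring A exists, and no substitution on a finished ring A is needed. One step gains three C–C bonds, the whole of ring A, the para oxygens already differentiated (methoxyl at C5, hydroxyl at C8) and a marker at C7. The forward reaction must insert 13 with its CH end next to the carbene carbon, insert a carbonyl ligand, and close onto the oxygen-bearing pyranone carbon.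

**12 to 8 and 9, by way of 10 and 11.** The Cr=C bond and the O–CH3 bond of the carbene are cut. The usual approach through an organolithium is closed, because a 4-pyranone metalated at this carbon is not a practical reagent. The polarity is therefore reversed: an electrophilic acyl carbon in 8 meets the nucleophilic chromate 10 made from 9. The forward reaction must achieve acyl substitution faster than attack on the pyranone, and then methylation at the acyl oxygen of 11.

**8 to 7 to 6.** These are functional group changes at the carboxyl carbon. The ester in 6 is a tert-butyl ester so that it can be removed with acid. Cleavage with hydroxide would add to C2 of the pyranone and open ring C.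

**6 to 3 and 4, by way of 5.** Ring C is cut at the flavone C2–C3 bond and at the O1–C8a bond. This divides the pyranone into an aroyl unit (4) and a four-carbon enaminone that already carries the carboxyl group (3). The forward reaction is acylation of the methyl-derived enolate of 3 by 4 to give 5, then closure by the enol oxygen with loss of the amino group.

**3 to 1 and 2.** The C=C bond between the active methylene of 1 and the formyl-equivalent carbon of 2 is cut; the forward reaction is a simple condensation.

## Alternatives that were turned down

**Alternative 1:** The chromone is unfolded completely, cutting C4a–C8a and O1–C2, to the open-chain polyketide A1, methyl 9-(3,4-dimethoxyphenyl)-3,5,7,9-tetraoxononanoate.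
- Forward key step: treatment of A1 with Mg(OMe)2 templates the chain so that the sixth chain carbon attacks the ester carbon in a Claisen condensation (C4a–C8a, ring A). Acid then lets the new phenol oxygen add to the aryl ketone and lose water (O1–C2, ring C), giving A2, 5,7-dihydroxy-3',4'-dimethoxyflavone.
- For it: it is biomimetic, closes two rings in one operation and needs no transition metal.
- Against it: a polyketide folding can only deliver the 5,7 pattern, so A2 has no oxygen at C8. A later hydroxylation must then choose C8 over the electronically similar C6 on a ring that can also scramble the two positions through ring opening. The chelated 5-hydroxyl would also need forcing methylation. A1 itself is a pentacarbonyl chain that can close by aldol as well as Claisen pathways.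
- Comparison: Alternative 1 is stronger in ring-forming economy and in avoiding stoichiometric chromium. The chosen route offers in its place an oxygen at C8 that is built in during ring formation, a marked C7, and a C5 that arrives methylated, so that no choice between C6 and C8 ever arises.

**Alternative 2:** Ring B is cut at C1'–C2' and C5'–C6', leading to the alkyne A3, 2-ethynyl-5,7,8-trimethoxy-4H-chromen-4-one, and the diene A4, 2,3-dimethoxybuta-1,3-diene.
- Forward key step: a low-valent cobalt catalyst made from CoBr2(dppe), Zn and ZnI2 joins A3 and A4 in a (4+2) cycloaddition to the 1,4-cyclohexadiene A5, 2-(4,5-dimethoxycyclohexa-1,4-dien-1-yl)-5,7,8-trimethoxy-4H-chromen-4-one. A5 then has to be dehydrogenated to the arene.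
- For it: it is convergent, catalytic in metal, and the symmetric diene fixes the 3',4'-oxygens without any regiochemical question.
- Against it: ring B is the easy ring. The whole difficulty of the 5,7,8 pattern is moved into A3, which would have to be made from A6, 1-(2-hydroxy-3,4,6-trimethoxyphenyl)ethanone. From A6 a classical aroylation and cyclization would reach the target in fewer steps than the detour through A3. A3 is also a doubly activated Michael acceptor, and A5 is a bis(enol ether) that hydrolyses easily and needs an extra oxidation.
- Comparison: Alternative 2 is stronger in convergence and metal economy. The chosen route builds the ring that is actually hard.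

**Alternative 3:** Only C4a–C5 is cut, which unravels ring A into a side chain on the pyranone carbon that becomes C8a: A7, racemic tert-butyl 4-[6-(3,4-dimethoxyphenyl)-4-oxo-4H-pyran-2-yl]-4-methoxy-3-oxobutanoate.
- Forward key step: heating A7 expels the ester alcohol and forms an acylketene. Enolization of the C7 ketone toward C8 gives a dienylketene that includes the pyranone C8a=C4a bond. 6π electrocyclization forms C4a–C5, and tautomerization gives A8, 5,7-dihydroxy-8,3',4'-trimethoxyflavone.
- For it: it shares the logic of the chosen route (ring A closed onto a preformed ring C through a dienylketene) but is metal-free. The closure is polarity-matched, since the nucleophilic α-carbon of the pyranone meets the ketene carbon. The C8 methoxyl is in place from the start.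
- Against it: A7 needs a 2,6-disubstituted pyranone with a four-carbon, doubly activated side chain, which costs more steps and is prone to retro-Claisen cleavage. The acylketene can be trapped or can dimerize before it enolizes in the right direction. A8 ends with a chelated 5-hydroxyl that resists methylation.
- Comparison: Alternative 3 is as strong or stronger in the key step itself and in avoiding chromium. The chosen route offers a precursor reached in five steps from bulk chemicals by a known pyranone assembly, a C5 oxygen that is methylated from the outset, and a C7 oxygen introduced by a mild C–B oxidation.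

Key step: step 6

## Route

Assumption: 3 is a push–pull alkene whose double-bond geometry is not fixed and is lost in step 2, so it is used as formed; NaC10H8 (sodium naphthalenide) for step 5 is taken from a titrated THF stock solution.

**Step 1**
Reactants: 1 tert-butyl 3-oxobutanoate (tert-butyl acetoacetate); 2 N,N-dimethylformamide dimethyl acetal
Product: 3 tert-butyl 2-[(dimethylamino)methylidene]-3-oxobutanoate
Conditions: neat, rt → 60 °C; volatiles removed in vacuo
Reagents that add atoms: none
Why: Condensation of the active methylene of a β-keto ester with an amide acetal (enaminone formation); the doubly activated CH2 reacts much faster than the methyl group.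

**Step 2**
Reactants: 3 tert-butyl 2-[(dimethylamino)methylidene]-3-oxobutanoate; 4 3,4-dimethoxybenzoyl chloride
Product: 6 tert-butyl 6-(3,4-dimethoxyphenyl)-4-oxo-4H-pyran-3-carboxylate, via diketo enaminone 5 (not isolated)
Conditions: 3 + 4 premixed in THF, added to LiN(SiMe3)2 (2.2 equiv), THF, −78 °C; then 1 M HCl, Et2O, rt
Reagents that add atoms: none
Why: In situ C-acylation of an enaminone anion: the amide base removes a methyl proton of 3, the dienolate is acylated at carbon by 4, and the second equivalent of base stores diketone 5 as its enolate. On acidification the enol oxygen adds to the aminomethylidene carbon and the amine is expelled (addition–elimination, 6-endo closure) to give the 4-pyranone.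

**Step 3**
Reactants: 6 tert-butyl 6-(3,4-dimethoxyphenyl)-4-oxo-4H-pyran-3-carboxylate
Product: 7 6-(3,4-dimethoxyphenyl)-4-oxo-4H-pyran-3-carboxylic acid
Conditions: CF3CO2H, CH2Cl2 (1:2), 0 °C → rt
Reagents that add atoms: none
Why: Acidolysis of a tert-butyl ester through the tert-butyl cation; no hydroxide is present, so the base-labile C2 of the pyranone is not attacked. The vinylogous β-keto acid should not decarboxylate at room temperature, because the enol that decarboxylation would give is a cyclic allene.

**Step 4**
Reactants: 7 6-(3,4-dimethoxyphenyl)-4-oxo-4H-pyran-3-carboxylic acid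
Product: 8 6-(3,4-dimethoxyphenyl)-4-oxo-4H-pyran-3-carbonyl chloride
Conditions: (COCl)2 (1.2 equiv), DMF (cat.), CH2Cl2, 0 °C → rt; concentrated and used crude
Reagents that add atoms: oxalyl chloride ClC(=O)C(=O)Cl
Why: Standard conversion of a carboxylic acid into its chloride through a catalytic chloroiminium species; the by-products are gases, and the crude chloride is used at once.

**Step 5**
Reactants: 8 6-(3,4-dimethoxyphenyl)-4-oxo-4H-pyran-3-carbonyl chloride; 9 hexacarbonylchromium
Product: 12 pentacarbonyl{[6-(3,4-dimethoxyphenyl)-4-oxo-4H-pyran-3-yl](methoxy)methylidene}chromium, via disodium pentacarbonylchromate 10 (not isolated), via sodium acylchromate 11 (not isolated)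
Conditions: 9 (1.0 equiv), NaC10H8 (2.0 equiv), THF, −78 → 0 °C; then 8, THF, −78 °C; solvent exchange to CH2Cl2; Me3OBF4 (1.05 equiv), −40 → 0 °C; Ar, dark
Reagents that add atoms: trimethyloxonium tetrafluoroborate C[O+](C)C.F[B-](F)(F)F
Why: Acyl substitution of the acid chloride by the strongly nucleophilic pentacarbonylchromate dianion gives the acylchromate, and O-methylation of this acylmetalate with the hard oxonium salt gives the methoxycarbene (the acid chloride variant of the Fischer carbene synthesis). Low temperature and one equivalent of each reagent should keep the dianion away from the pyranone C2 and the oxonium salt away from the pyranone carbonyl oxygen.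

**Step 6**
Reactants: 12 pentacarbonyl{[6-(3,4-dimethoxyphenyl)-4-oxo-4H-pyran-3-yl](methoxy)methylidene}chromium; 13 2-ethynyl-4,4,5,5-tetramethyl-1,3,2-dioxaborolane
Product: 15 2-(3,4-dimethoxyphenyl)-8-hydroxy-5-methoxy-7-(4,4,5,5-tetramethyl-1,3,2-dioxaborolan-2-yl)-4H-chromen-4-one, via tricarbonylchromium arene complex 14 (not isolated)
Conditions: 13 (2 equiv), THF (0.05 M), 50 °C, Ar, dark; then air, Et2O, rt, filtration through Celite
Reagents that add atoms: none
Why: Heat removes one cis carbonyl ligand from 12 (the pyranone C4 carbonyl can hold the vacant site as a five-membered chelate), 13 coordinates and inserts into the Cr=C bond so that its CH carbon bonds to the carbene carbon (C5–C6) and its boron-bearing carbon becomes the new carbene carbon, and a carbonyl ligand then inserts to give a chromium-bound dienylketene (C7–C8). Ring A closes by thermal 6π electrocyclization of this dienylketene, the ketene carbon bonding to the oxygen-bearing C2 of the pyranone (C8–C8a), and loss of the C8a hydrogen by tautomerization gives the phenol as its arene tricarbonylchromium complex 14, from which air releases 15. The closest known reaction type is the Dötz benzannulation of alkenyl and aryl methoxycarbene chromium complexes with alkynylboronates, which gives ortho-boryl hydroquinone monomethyl ethers. Two selectivities are needed. The first is the sense of alkyne insertion (hydrogen at C6, boron at C7): the larger alkyne substituent avoids the substituted carbene carbon and ends up next to the carbonyl-derived carbon, and the pinacolboryl group is by far the larger end of 13. The second is benzannulation over cyclopentannulation without carbonyl insertion: a chromium alkoxycarbene, an ether solvent and a moderate temperature all favour insertion, and the conjugated, electron-poor alkenyl group should do the same. The ring fusion needs no control, since the only pyranone position that can close the six-membered ring is C2, the other neighbour of the carbene-bearing carbon being the C4 carbonyl carbon. No stereocentre is formed.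

**Step 7**
Reactants: 15 2-(3,4-dimethoxyphenyl)-8-hydroxy-5-methoxy-7-(4,4,5,5-tetramethyl-1,3,2-dioxaborolan-2-yl)-4H-chromen-4-one
Product: 16 2-(3,4-dimethoxyphenyl)-7,8-dihydroxy-5-methoxy-4H-chromen-4-one
Conditions: 30% H2O2 (1.5 equiv), pH 7 phosphate buffer, THF, 0 °C, Ar; then aq. Na2S2O3
Reagents that add atoms: hydrogen peroxide OO
Why: Oxidation of an arylboronic ester: hydroperoxide adds to boron, the aryl group migrates from boron to oxygen with its position unchanged, and the borate is hydrolysed to the phenol. Near-neutral buffer, low temperature and exclusion of air should keep the catechol from going on to a quinone and keep hydroxide away from the pyranone.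

**Step 8**
Reactants: 16 2-(3,4-dimethoxyphenyl)-7,8-dihydroxy-5-methoxy-4H-chromen-4-one
Product: 17 isosinensetin, 2-(3,4-dimethoxyphenyl)-5,7,8-trimethoxy-4H-chromen-4-one
Conditions: Me2SO4 (3 equiv), K2CO3 (4 equiv), acetone, reflux, Ar
Reagents that add atoms: dimethyl sulfate COS(=O)(=O)OC
Why: Williamson O-methylation of both phenols with a carbonate base; neither hydroxyl is hydrogen-bonded to the C4 carbonyl, so both should react under ordinary conditions, and the C5 methoxyl is already in place.

## Compound list

1 | tert-butyl 3-oxobutanoate | CC(=O)CC(=O)OC(C)(C)C | starting material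
2 | N,N-dimethylformamide dimethyl acetal | COC(OC)N(C)C | starting material
3 | tert-butyl 2-[(dimethylamino)methylidene]-3-oxobutanoate | CC(=O)C(=CN(C)C)C(=O)OC(C)(C)C | intermediate
4 | 3,4-dimethoxybenzoyl chloride | COc1ccc(C(=O)Cl)cc1OC | starting material
5 | tert-butyl 5-(3,4-dimethoxyphenyl)-2-[(dimethylamino)methylidene]-3,5-dioxopentanoate (formed as its lithium enolate, shown neutral) | COc1ccc(C(=O)CC(=O)C(=CN(C)C)C(=O)OC(C)(C)C)cc1OC | intermediate
6 | tert-butyl 6-(3,4-dimethoxyphenyl)-4-oxo-4H-pyran-3-carboxylate | COc1ccc(-c2cc(=O)c(C(=O)OC(C)(C)C)co2)cc1OC | intermediate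
7 | 6-(3,4-dimethoxyphenyl)-4-oxo-4H-pyran-3-carboxylic acid | COc1ccc(-c2cc(=O)c(C(=O)O)co2)cc1OC | intermediate
8 | 6-(3,4-dimethoxyphenyl)-4-oxo-4H-pyran-3-carbonyl chloride | COc1ccc(-c2cc(=O)c(C(=O)Cl)co2)cc1OC | intermediate
9 | hexacarbonylchromium, Cr(CO)6 | O=C=[Cr](=C=O)(=C=O)(=C=O)(=C=O)=C=O | starting material
10 | disodium pentacarbonylchromate, Na2Cr(CO)5 | [Na+].[Na+].O=C=[Cr-2](=C=O)(=C=O)(=C=O)=C=O | intermediate
11 | sodium pentacarbonyl[6-(3,4-dimethoxyphenyl)-4-oxo-4H-pyran-3-carbonyl]chromate | [Na+].[O-]C(=[Cr](=C=O)(=C=O)(=C=O)(=C=O)=C=O)c1coc(-c2ccc(OC)c(OC)c2)cc1=O | intermediate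
12 | pentacarbonyl{[6-(3,4-dimethoxyphenyl)-4-oxo-4H-pyran-3-yl](methoxy)methylidene}chromium | COC(=[Cr](=C=O)(=C=O)(=C=O)(=C=O)=C=O)c1coc(-c2ccc(OC)c(OC)c2)cc1=O | intermediate
13 | 2-ethynyl-4,4,5,5-tetramethyl-1,3,2-dioxaborolane | C#CB1OC(C)(C)C(C)(C)O1 | starting material
14 | tricarbonylchromium complex of 15, bound η6 to ring A (the SMILES shows the Cr(CO)3 unit as a separate component) | COc1ccc(-c2cc(=O)c3c(OC)cc(B4OC(C)(C)C(C)(C)O4)c(O)c3o2)cc1OC.O=C=[Cr](=C=O)=C=O | intermediate
15 | 2-(3,4-dimethoxyphenyl)-8-hydroxy-5-methoxy-7-(4,4,5,5-tetramethyl-1,3,2-dioxaborolan-2-yl)-4H-chromen-4-one | COc1ccc(-c2cc(=O)c3c(OC)cc(B4OC(C)(C)C(C)(C)O4)c(O)c3o2)cc1OC | intermediate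
16 | 2-(3,4-dimethoxyphenyl)-7,8-dihydroxy-5-methoxy-4H-chromen-4-one | COc1ccc(-c2cc(=O)c3c(OC)cc(O)c(O)c3o2)cc1OC | intermediate
17 | isosinensetin, 2-(3,4-dimethoxyphenyl)-5,7,8-trimethoxy-4H-chromen-4-one | COc1ccc(-c2cc(=O)c3c(OC)cc(OC)c(OC)c3o2)cc1OC | target

## Step count and risks

Total step count: 8. Longest linear sequence: 8 steps (1 → 3 → 6 → 7 → 8 → 12 → 15 → 16 → 17); 2, 4, 9 and 13 enter as purchased reagents.

**Step 6 (key step).**
- What may go wrong: diversion of the vinylcarbene intermediate before carbonyl insertion (cyclopentannulation onto the pyranone, or capture by the pyranone carbonyl oxygen), because the alkenyl unit here is an electron-poor, chelating vinylogous ester and not a simple alkene. Alkyne insertion in the reverse sense would put boron at C6. The ortho-hydroxy boronate could lose boron by protodeboronation during decomplexation or chromatography.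
- Fallback, from 12 back to 16: the same benzannulation with 3,3-diethoxyprop-1-yne, a plain terminal alkyne whose substituent is placed next to the new hydroxyl, should give 7-(diethoxymethyl)-2-(3,4-dimethoxyphenyl)-8-hydroxy-5-methoxy-4H-chromen-4-one F1. Dilute aqueous acid would unmask the salicylaldehyde 2-(3,4-dimethoxyphenyl)-8-hydroxy-5-methoxy-4-oxo-4H-chromene-7-carbaldehyde F2. Dakin oxidation (H2O2, dilute aqueous NaOH, 0 °C, Ar) would convert the formyl group into the C7 hydroxyl and rejoin the route at 16. The C7 oxygen then comes from an aryl migration in a formyl group and not from a C–B bond.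

**Step 5.**
- What may go wrong: electron transfer from the dianion to the pyranone or conjugate attack at its C2 in competition with acyl substitution, and methylation of the pyranone carbonyl oxygen by the oxonium salt.
- Fallback, from 7 back to 12: iododecarboxylation of 7 (N-iodosuccinimide, LiOAc cat., MeCN–H2O) exchanges the carboxyl group for iodine at the same carbon to give 2-(3,4-dimethoxyphenyl)-5-iodo-4H-pyran-4-one F3. Iodine–magnesium exchange with iPrMgCl·LiCl in THF at −40 °C gives the pyranonylmagnesium chloride F4, which is not isolated. Its addition to 9 gives the chloromagnesium acylchromate F5, also not isolated, and Me3OBF4 then gives 12. The acylmetalate is built by the organometallic route, so the reducing dianion is avoided.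

**Step 7.**
- What may go wrong: over-oxidation of the electron-rich product (a catechol that is also a hydroquinone monoether) by peroxide or air, or attack of peroxide anion on the pyranone.
- Fallback, from 15 back to 17: the C8 hydroxyl is methylated first (MeI, K2CO3, DMF, rt) to give 2-(3,4-dimethoxyphenyl)-5,8-dimethoxy-7-(4,4,5,5-tetramethyl-1,3,2-dioxaborolan-2-yl)-4H-chromen-4-one F6. Buffered H2O2 oxidation of the C–B bond then gives the monophenol 2-(3,4-dimethoxyphenyl)-7-hydroxy-5,8-dimethoxy-4H-chromen-4-one F7, which is neither a catechol nor a free hydroquinone. Methylation (Me2SO4, K2CO3, acetone) gives 17. This costs one step more.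

**Step 2.**
- What may go wrong: O-acylation or double acylation of the enaminone anion, or attack of the amide base on the acid chloride. Partial loss of the tert-butyl group in the acid treatment would be harmless, since step 3 removes it anyway.
- Fallback, from 1 back to 6: the 2,4-dianion of 1 (NaH, then n-BuLi, THF, 0 °C) is acylated at its terminal carbon by methyl 3,4-dimethoxybenzoate to give tert-butyl 5-(3,4-dimethoxyphenyl)-3,5-dioxopentanoate F8. Condensation of F8 with 2 at the methylene between ketone and ester, then brief acid treatment, closes the same pyranone 6. The order of C-acylation and aminomethylenation is thus reversed. Condensation at the other methylene of F8 is a risk of this fallback, since only the adduct at the ester-flanked methylene can close to 6.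

## Further compounds

F1 | step 6 | 7-(diethoxymethyl)-2-(3,4-dimethoxyphenyl)-8-hydroxy-5-methoxy-4H-chromen-4-one | CCOC(OCC)c1cc(OC)c2c(=O)cc(-c3ccc(OC)c(OC)c3)oc2c1O
F2 | step 6 | 2-(3,4-dimethoxyphenyl)-8-hydroxy-5-methoxy-4-oxo-4H-chromene-7-carbaldehyde | O=Cc1cc(OC)c2c(=O)cc(-c3ccc(OC)c(OC)c3)oc2c1O
F3 | step 5 | 2-(3,4-dimethoxyphenyl)-5-iodo-4H-pyran-4-one | COc1ccc(-c2cc(=O)c(I)co2)cc1OC
F4 | step 5 | chloro[6-(3,4-dimethoxyphenyl)-4-oxo-4H-pyran-3-yl]magnesium | COc1ccc(-c2cc(=O)c([Mg]Cl)co2)cc1OC
F5 | step 5 | chloromagnesium pentacarbonyl[6-(3,4-dimethoxyphenyl)-4-oxo-4H-pyran-3-carbonyl]chromate | [Mg+2].[Cl-].[O-]C(=[Cr](=C=O)(=C=O)(=C=O)(=C=O)=C=O)c1coc(-c2ccc(OC)c(OC)c2)cc1=O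
F6 | step 7 | 2-(3,4-dimethoxyphenyl)-5,8-dimethoxy-7-(4,4,5,5-tetramethyl-1,3,2-dioxaborolan-2-yl)-4H-chromen-4-one | COc1ccc(-c2cc(=O)c3c(OC)cc(B4OC(C)(C)C(C)(C)O4)c(OC)c3o2)cc1OC
F7 | step 7 | 2-(3,4-dimethoxyphenyl)-7-hydroxy-5,8-dimethoxy-4H-chromen-4-one | COc1ccc(-c2cc(=O)c3c(OC)cc(O)c(OC)c3o2)cc1OC
F8 | step 2 | tert-butyl 5-(3,4-dimethoxyphenyl)-3,5-dioxopentanoate | COc1ccc(C(=O)CC(=O)CC(=O)OC(C)(C)C)cc1OC
A1 | alternative 1 | methyl 9-(3,4-dimethoxyphenyl)-3,5,7,9-tetraoxononanoate | COC(=O)CC(=O)CC(=O)CC(=O)CC(=O)c1ccc(OC)c(OC)c1
A2 | alternative 1 | 5,7-dihydroxy-3',4'-dimethoxyflavone | COc1ccc(-c2cc(=O)c3c(O)cc(O)cc3o2)cc1OC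
A3 | alternative 2 | 2-ethynyl-5,7,8-trimethoxy-4H-chromen-4-one | C#Cc1cc(=O)c2c(OC)cc(OC)c(OC)c2o1
A4 | alternative 2 | 2,3-dimethoxybuta-1,3-diene | C=C(OC)C(=C)OC
A5 | alternative 2 | 2-(4,5-dimethoxycyclohexa-1,4-dien-1-yl)-5,7,8-trimethoxy-4H-chromen-4-one | COC1=C(OC)CC(c2cc(=O)c3c(OC)cc(OC)c(OC)c3o2)=CC1
A6 | alternative 2 | 1-(2-hydroxy-3,4,6-trimethoxyphenyl)ethanone | CC(=O)c1c(O)c(OC)c(OC)cc1OC
A7 | alternative 3 | tert-butyl 4-[6-(3,4-dimethoxyphenyl)-4-oxo-4H-pyran-2-yl]-4-methoxy-3-oxobutanoate (racemic) | COc1ccc(-c2cc(=O)cc(C(OC)C(=O)CC(=O)OC(C)(C)C)o2)cc1OC
A8 | alternative 3 | 5,7-dihydroxy-8,3',4'-trimethoxyflavone | COc1ccc(-c2cc(=O)c3c(O)cc(O)c(OC)c3o2)cc1OC
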